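The route exploits the tetronic acid ring (O1, C2, C3, C4, C5). Cut at C3–C4, its O1–C5=C6 unit is the enol oxygen and double bond of an α-keto ester whose ester carbon is C4, and C2, C3 and the C3 methyl are a propanoyl group on O1. One base-mediated Dieckmann closure therefore makes C3–C4, builds the five-membered ring and frees the C4 hydroxyl unprotected, leaving the Z C5=C6 bond and stereocentre C7 untouched. Its precursor is the methyl (Z)-2-(propanoyloxy)enoate 24, which already carries the whole (S)-configured bis-furyl chain, assembled from a Roche-ester alkene and a bis-furyl (E)-vinyl iodide by B-alkyl Suzuki coupling.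

Key step: step 15

Remark: atom labels follow the tetronic acid (O1, C2–C5) and run on along the chain (C6 vinyl CH, C7 stereocentre, C11=C12 trisubstituted alkene, C14 on the furan); carbinol 4 is racemic, which does not matter because its centre becomes CH2 in step 2.

Step 1
Reactants: 1 3-bromofuran; 2 4-bromofuran-2-carbaldehyde
Product: 4 (4-bromofuran-2-yl)(furan-3-yl)methanol (racemic), via furan-3-yllithium 3 (not isolated)
Conditions: 1, n-BuLi, THF, –78 °C; then 2, –78 °C; aq NH4Cl
Reagents that add atoms: none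
Why: Bromine–lithium exchange gives the 3-lithiofuran, which holds its position at –78 °C, and its 1,2-addition to the aldehyde is faster than exchange with the ring bromide of 2.

Step 2
Reactants: 4 (4-bromofuran-2-yl)(furan-3-yl)methanol
Product: 5 4-bromo-2-(furan-3-ylmethyl)furan
Conditions: Et3SiH, TFA, CH2Cl2, –20 to 0 °C
Reagents that add atoms: none
Why: Ionic hydrogenation, in which the carbenium ion stabilised by both furans is captured by hydride from excess silane, the ring bromide damping the nucleophilicity of the furan that could otherwise attack the cation.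

Step 3
Reactants: 5 4-bromo-2-(furan-3-ylmethyl)furan; 6 (4-bromobut-1-yn-1-yl)trimethylsilane
Product: 8 {4-[5-(furan-3-ylmethyl)furan-3-yl]but-1-yn-1-yl}trimethylsilane, via [4-(trimethylsilyl)but-3-yn-1-yl]zinc bromide 7 (not isolated)
Conditions: 6, Zn dust, I2 (cat.), DMA, 70 °C; then 5, Pd(OAc)2 (cat.), SPhos (cat.), THF, 50 °C
Reagents that add atoms: none
Why: Negishi cross-coupling of a primary alkylzinc halide with a heteroaryl bromide, the electron-rich biarylphosphine favouring insertion into the furyl C–Br bond and reductive elimination over β-hydride loss while the silyl cap keeps the alkyne inert.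

Step 4
Reactants: 8 {4-[5-(furan-3-ylmethyl)furan-3-yl]but-1-yn-1-yl}trimethylsilane
Product: 9 4-(but-3-yn-1-yl)-2-(furan-3-ylmethyl)furan
Conditions: K2CO3, MeOH, rt
Reagents that add atoms: none
Why: Methoxide-mediated protodesilylation of an alkynylsilane, with nothing else in 8 labile to mild base.

Step 5
Reactants: 9 4-(but-3-yn-1-yl)-2-(furan-3-ylmethyl)furan
Product: 11 2-(furan-3-ylmethyl)-4-[(E)-4-iodo-3-methylbut-3-en-1-yl]furan, via (E)-alkenyldimethylalane 10 (not isolated)
Conditions: Me3Al, Cp2ZrCl2 (cat.), CH2Cl2, 0 °C to rt; then I2, THF, –30 to 0 °C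
Reagents that add atoms: trimethylaluminium, C[Al](C)C; iodine, II
Why: Negishi zirconium-catalysed carboalumination adds methyl and aluminium syn across the terminal alkyne with methyl on the internal carbon, and iodinolysis of the C–Al bond with retention fixes the (E)-vinyl iodide.

Step 6
Reactants: 12 methyl (R)-3-hydroxy-2-methylpropanoate
Product: 13 methyl (R)-3-[(tert-butyldiphenylsilyl)oxy]-2-methylpropanoate
Conditions: TBDPSCl, imidazole, DMF, 0 °C to rt
Reagents that add atoms: tert-butyl(chloro)diphenylsilane, CC(C)(C)[Si](Cl)(c1ccccc1)c1ccccc1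
Why: Imidazole-promoted silylation of the primary alcohol, the bulky silyl group being chosen because it resists the 1,3-O-to-O migration that would racemise alcohol 14; the future C7 centre is carried over from 12.

Step 7
Reactants: 13 methyl (R)-3-[(tert-butyldiphenylsilyl)oxy]-2-methylpropanoate
Product: 14 (S)-3-[(tert-butyldiphenylsilyl)oxy]-2-methylpropan-1-ol
Conditions: i-Bu2AlH, CH2Cl2, –78 to 0 °C; aq potassium sodium tartrate
Reagents that add atoms: none
Why: Aluminium hydride reduction of the ester to the primary alcohol under non-basic conditions that leave the adjacent stereocentre intact (the descriptor changes only through CIP priorities).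

Step 8
Reactants: 14 (S)-3-[(tert-butyldiphenylsilyl)oxy]-2-methylpropan-1-ol
Product: 15 (R)-tert-butyl(3-iodo-2-methylpropoxy)diphenylsilane
Conditions: I2, PPh3, imidazole, CH2Cl2, 0 °C to rt
Reagents that add atoms: iodine, II
Why: Appel-type (Garegg–Samuelsson) iodination through the alkoxyphosphonium ion, with SN2 displacement at the primary carbon and no bond to the stereocentre broken.

Step 9
Reactants: 15 (R)-tert-butyl(3-iodo-2-methylpropoxy)diphenylsilane
Product: 16 (S)-tert-butyl[(2-methylpent-4-en-1-yl)oxy]diphenylsilane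
Conditions: CH2=CHMgBr, CuI (0.3 equiv), THF/DMPU, –30 °C to rt
Reagents that add atoms: vinylmagnesium bromide, C=C[Mg]Br
Why: Copper-mediated cross-coupling of a vinyl Grignard reagent (through the vinylcuprate) with a primary alkyl iodide, the stereocentre lying β to the reacting carbon.

Step 10
Reactants: 16 (S)-tert-butyl[(2-methylpent-4-en-1-yl)oxy]diphenylsilane; 11 2-(furan-3-ylmethyl)-4-[(E)-4-iodo-3-methylbut-3-en-1-yl]furan
Product: 18 tert-butyl({(2S,6E)-9-[5-(furan-3-ylmethyl)furan-3-yl]-2,7-dimethylnon-6-en-1-yl}oxy)diphenylsilane, via B-alkyl-9-BBN adduct 17 (not isolated)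
Conditions: 16, 9-BBN, THF, 0 °C to rt; then 11, PdCl2(dppf) (cat.), aq K3PO4, DMF, rt
Reagents that add atoms: none
Why: Anti-Markovnikov hydroboration of the terminal alkene followed by B-alkyl Suzuki–Miyaura coupling, which forms C10–C11 with retention of the (E)-geometry of the vinyl iodide; silyl ether and furans are inert.

Step 11
Reactants: 18 tert-butyl({(2S,6E)-9-[5-(furan-3-ylmethyl)furan-3-yl]-2,7-dimethylnon-6-en-1-yl}oxy)diphenylsilane
Product: 19 (2S,6E)-9-[5-(furan-3-ylmethyl)furan-3-yl]-2,7-dimethylnon-6-en-1-ol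
Conditions: Bu4NF, THF, rt
Reagents that add atoms: none
Why: Fluoride-driven desilylation, which the furans and the trisubstituted alkene tolerate.

Step 12
Reactants: 19 (2S,6E)-9-[5-(furan-3-ylmethyl)furan-3-yl]-2,7-dimethylnon-6-en-1-ol
Product: 20 4-[(3E,8S)-9-bromo-3,8-dimethylnon-3-en-1-yl]-2-(furan-3-ylmethyl)furan
Conditions: CBr4, PPh3, CH2Cl2, 0 °C
Reagents that add atoms: tetrabromomethane, BrC(Br)(Br)Br
Why: Appel bromination of the primary alcohol under near-neutral conditions, with displacement at C6 only.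

Step 13
Reactants: 20 4-[(3E,8S)-9-bromo-3,8-dimethylnon-3-en-1-yl]-2-(furan-3-ylmethyl)furan; 21 dimethyl oxalate
Product: 23 methyl (4S,8E)-11-[5-(furan-3-ylmethyl)furan-3-yl]-4,9-dimethyl-2-oxoundec-8-enoate, via C6 Grignard reagent 22 (not isolated)
Conditions: Mg turnings, BrCH2CH2Br (cat.), THF, rt to 40 °C; then added to 21 (3 equiv), THF, –78 °C; aq NH4Cl at –78 °C
Reagents that add atoms: none
Why: Acyl substitution of an oxalate ester by a Grignard reagent, where inverse addition to excess oxalate at –78 °C keeps the magnesium hemiketal intact until the quench so that only one ester is replaced; C7 is β to the new ketone and cannot epimerise.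

Step 14
Reactants: 23 methyl (4S,8E)-11-[5-(furan-3-ylmethyl)furan-3-yl]-4,9-dimethyl-2-oxoundec-8-enoate
Product: 24 methyl (2Z,4S,8E)-11-[5-(furan-3-ylmethyl)furan-3-yl]-4,9-dimethyl-2-(propanoyloxy)undeca-2,8-dienoate
Conditions: (EtCO)2O, Et3N, DMAP (cat.), CH2Cl2, 0 °C to rt
Reagents that add atoms: propanoic anhydride, CCC(=O)OC(=O)CC
Why: DMAP-catalysed O-acylation of the α-keto ester enol, which can form only toward C6, and is expected to favour the less strained Z enol ester with the C7 branch trans to the methoxycarbonyl group.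

Step 15
Reactants: 24 methyl (2Z,4S,8E)-11-[5-(furan-3-ylmethyl)furan-3-yl]-4,9-dimethyl-2-(propanoyloxy)undeca-2,8-dienoate
Product: 26 (5Z)-5-{(2S,6E)-9-[5-(furan-3-ylmethyl)furan-3-yl]-2,7-dimethylnon-6-en-1-ylidene}-4-hydroxy-3-methylfuran-2(5H)-one, via lithium tetronate 25 (not isolated)
Conditions: LiN(SiMe3)2 (2.3 equiv), THF, –78 to –20 °C, 24 added slowly to the base; then cold 1 M HCl
Reagents that add atoms: none
Why: Dieckmann (intramolecular Claisen) condensation: the hindered amide removes an α-proton of the propanoyl group, the enolate carbon C3 adds to the neighbouring methoxycarbonyl carbon C4, methoxide leaves, and the resulting 2,4-dione is deprotonated at once to the delocalised tetronate 25, which drives the sequence forward until acidification releases 26. The closest known reaction type is the amide-base cyclisation of α-acyloxy esters and of enol esters of α-keto esters to tetronic acids and 5-ylidene tetronic acids. The one ring formed (O1, C2, C3, C4, C5) closes 5-exo-trig at the ester carbonyl, in the enolendo sense that is routine for this class of closure. No stereocentre is created, and the C7 configuration and the Z C5=C6 geometry are carried through because no bond to C5, C6 or C7 is made or broken. The step needs deprotonation of the propanoyl CH2 to win over γ-deprotonation at C7, and ring closure to win over loss of methylketene from the enolate. The unhindered CH2 of an enol (phenol-like) ester is the kinetic site for a bulky base, nucleophile and electrophile are both held on sp2 C5, and the tetronate anion once formed resists further deprotonation.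

Compound list
1 | 3-bromofuran | Brc1ccoc1 | starting material
2 | 4-bromofuran-2-carbaldehyde | O=Cc1cc(Br)co1 | starting material
3 | furan-3-yllithium | [Li]c1ccoc1 | intermediate
4 | (4-bromofuran-2-yl)(furan-3-yl)methanol (racemic) | OC(c1ccoc1)c1cc(Br)co1 | intermediate
5 | 4-bromo-2-(furan-3-ylmethyl)furan | Brc1coc(Cc2ccoc2)c1 | intermediate
6 | (4-bromobut-1-yn-1-yl)trimethylsilane | C[Si](C)(C)C#CCCBr | starting material
7 | [4-(trimethylsilyl)but-3-yn-1-yl]zinc bromide | C[Si](C)(C)C#CCC[Zn]Br | intermediate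
8 | {4-[5-(furan-3-ylmethyl)furan-3-yl]but-1-yn-1-yl}trimethylsilane | C[Si](C)(C)C#CCCc1coc(Cc2ccoc2)c1 | intermediate
9 | 4-(but-3-yn-1-yl)-2-(furan-3-ylmethyl)furan | C#CCCc1coc(Cc2ccoc2)c1 | intermediate
10 | {(E)-4-[5-(furan-3-ylmethyl)furan-3-yl]-2-methylbut-1-en-1-yl}dimethylalumane | C[Al](C)/C=C(\C)CCc1coc(Cc2ccoc2)c1 | intermediate
11 | 2-(furan-3-ylmethyl)-4-[(E)-4-iodo-3-methylbut-3-en-1-yl]furan | I/C=C(\C)CCc1coc(Cc2ccoc2)c1 | intermediate
12 | methyl (R)-3-hydroxy-2-methylpropanoate | OC[C@@H](C)C(=O)OC | starting material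
13 | methyl (R)-3-[(tert-butyldiphenylsilyl)oxy]-2-methylpropanoate | CC(C)(C)[Si](c1ccccc1)(c1ccccc1)OC[C@@H](C)C(=O)OC | intermediate
14 | (S)-3-[(tert-butyldiphenylsilyl)oxy]-2-methylpropan-1-ol | CC(C)(C)[Si](c1ccccc1)(c1ccccc1)OC[C@@H](C)CO | intermediate
15 | (R)-tert-butyl(3-iodo-2-methylpropoxy)diphenylsilane | CC(C)(C)[Si](c1ccccc1)(c1ccccc1)OC[C@@H](C)CI | intermediate
16 | (S)-tert-butyl[(2-methylpent-4-en-1-yl)oxy]diphenylsilane | CC(C)(C)[Si](c1ccccc1)(c1ccccc1)OC[C@@H](C)CC=C | intermediate
17 | (S)-9-{5-[(tert-butyldiphenylsilyl)oxy]-4-methylpentyl}-9-borabicyclo[3.3.1]nonane | CC(C)(C)[Si](c1ccccc1)(c1ccccc1)OC[C@@H](C)CCCB1C2CCCC1CCC2 | intermediate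
18 | tert-butyl({(2S,6E)-9-[5-(furan-3-ylmethyl)furan-3-yl]-2,7-dimethylnon-6-en-1-yl}oxy)diphenylsilane | CC(C)(C)[Si](c1ccccc1)(c1ccccc1)OC[C@@H](C)CCC/C=C(\C)CCc1coc(Cc2ccoc2)c1 | intermediate
19 | (2S,6E)-9-[5-(furan-3-ylmethyl)furan-3-yl]-2,7-dimethylnon-6-en-1-ol | OC[C@@H](C)CCC/C=C(\C)CCc1coc(Cc2ccoc2)c1 | intermediate
20 | 4-[(3E,8S)-9-bromo-3,8-dimethylnon-3-en-1-yl]-2-(furan-3-ylmethyl)furan | BrC[C@@H](C)CCC/C=C(\C)CCc1coc(Cc2ccoc2)c1 | intermediate
21 | dimethyl oxalate | COC(=O)C(=O)OC | starting material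
22 | {(2S,6E)-9-[5-(furan-3-ylmethyl)furan-3-yl]-2,7-dimethylnon-6-en-1-yl}magnesium bromide | Br[Mg]C[C@@H](C)CCC/C=C(\C)CCc1coc(Cc2ccoc2)c1 | intermediate
23 | methyl (4S,8E)-11-[5-(furan-3-ylmethyl)furan-3-yl]-4,9-dimethyl-2-oxoundec-8-enoate | COC(=O)C(=O)C[C@@H](C)CCC/C=C(\C)CCc1coc(Cc2ccoc2)c1 | intermediate
24 | methyl (2Z,4S,8E)-11-[5-(furan-3-ylmethyl)furan-3-yl]-4,9-dimethyl-2-(propanoyloxy)undeca-2,8-dienoate | CCC(=O)O/C(=C\[C@@H](C)CCC/C=C(\C)CCc1coc(Cc2ccoc2)c1)C(=O)OC | intermediate
25 | lithium (5Z)-2-{(2S,6E)-9-[5-(furan-3-ylmethyl)furan-3-yl]-2,7-dimethylnon-6-en-1-ylidene}-4-methyl-5-oxo-2,5-dihydrofuran-3-olate (lithium tetronate) | CC1=C([O-])/C(=C/[C@@H](C)CCC/C=C(\C)CCc2coc(Cc3ccoc3)c2)OC1=O.[Li+] | intermediate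
26 | (5Z)-5-{(2S,6E)-9-[5-(furan-3-ylmethyl)furan-3-yl]-2,7-dimethylnon-6-en-1-ylidene}-4-hydroxy-3-methylfuran-2(5H)-one | CC1=C(O)/C(=C/[C@@H](C)CCC/C=C(\C)CCc2coc(Cc3ccoc3)c2)OC1=O | target

Total step count: 15. Longest linear sequence: 11 steps (steps 1–5, then 10–15); the Roche-ester branch (steps 6–9) joins at step 10.

Steps most likely to fail

Step 15. The propanoate enolate may lose methylketene by E1cB fragmentation faster than it cyclises, or the base may remove the γ-proton at C7 and erode its configuration. The fallback sets out from alcohol 19 and comes back at target 26, replacing the C3–C4 closure by a C5=C6 olefination on a ready-made tetronate. Alcohol 19 would be oxidised with Dess–Martin periodinane (NaHCO3, CH2Cl2) to (2S,6E)-9-[5-(furan-3-ylmethyl)furan-3-yl]-2,7-dimethylnon-6-enal F1. Addition of the C5 lithium anion of the known 4-methoxy-3-methylfuran-2(5H)-one (LiN(i-Pr)2, THF, –78 °C) should give the aldol adduct 5-{(2S,6E)-9-[5-(furan-3-ylmethyl)furan-3-yl]-1-hydroxy-2,7-dimethylnon-6-en-1-yl}-4-methoxy-3-methylfuran-2(5H)-one F2 as a diastereomer mixture. Mesylation (MsCl, Et3N, CH2Cl2, 0 °C) would give the methanesulfonate of that adduct F3, and DBU should eliminate it to the (Z)-5-ylidene O-methyl tetronate F4. O-Demethylation with LiSPr in DMPU would then give 26.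

Step 14. Amine-induced self-aldol condensation of α-keto ester 23 may compete with O-acylation, or the acylation may not settle cleanly on the Z enol ester.

Step 2. Friedel–Crafts attack of a furan on the bis-furyl carbenium ion (oligomerisation) or acid-induced furan ring opening may compete with hydride transfer. The fallback sets out from carbinol 4 and comes back at 5 through base-only chemistry with no cationic intermediate. Carbinol 4 would be oxidised with MnO2 (CH2Cl2, rt) to (4-bromofuran-2-yl)(furan-3-yl)methanone F5. Condensation with N2H4·H2O (EtOH, reflux) would give (4-bromofuran-2-yl)(furan-3-yl)methanone hydrazone F6. Slow addition of the hydrazone to KOt-Bu in DMSO at rt (Cram-modified Wolff–Kishner reduction) should give 5 with loss of dinitrogen.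

Further compounds
F1 | step 15 | (2S,6E)-9-[5-(furan-3-ylmethyl)furan-3-yl]-2,7-dimethylnon-6-enal | O=C[C@@H](C)CCC/C=C(\C)CCc1coc(Cc2ccoc2)c1
F2 | step 15 | 5-{(2S,6E)-9-[5-(furan-3-ylmethyl)furan-3-yl]-1-hydroxy-2,7-dimethylnon-6-en-1-yl}-4-methoxy-3-methylfuran-2(5H)-one (diastereomer mixture) | CC1=C(OC)C(C(O)[C@@H](C)CCC/C=C(\C)CCc2coc(Cc3ccoc3)c2)OC1=O
F3 | step 15 | methanesulfonate of F2 | CC1=C(OC)C(C(OS(C)(=O)=O)[C@@H](C)CCC/C=C(\C)CCc2coc(Cc3ccoc3)c2)OC1=O
F4 | step 15 | (5Z)-5-{(2S,6E)-9-[5-(furan-3-ylmethyl)furan-3-yl]-2,7-dimethylnon-6-en-1-ylidene}-4-methoxy-3-methylfuran-2(5H)-one | CC1=C(OC)/C(=C/[C@@H](C)CCC/C=C(\C)CCc2coc(Cc3ccoc3)c2)OC1=O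
F5 | step 2 | (4-bromofuran-2-yl)(furan-3-yl)methanone | O=C(c1ccoc1)c1cc(Br)co1
F6 | step 2 | (4-bromofuran-2-yl)(furan-3-yl)methanone hydrazone | NN=C(c1ccoc1)c1cc(Br)co1
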